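**Retrosynthetic overview**

1. Agastinol 22 is cut at the C6–O ester bond into carbinol 18 and 4-(benzyloxy)benzoic acid 19, with three benzyl ethers removed last; C6 of 18 is the reduced carbon of the C3 methyl ester 17.
2. Feature used: the oxolane O1–C2(aryl)–C3–C4(benzyl)–C5H2 carries one exocyclic carbon (C6) on C3, the pattern left by a Wolff ring contraction. Ester 17 is therefore traced to trans-3-diazo-2-aryl-5-benzyltetrahydropyran-4-one 14: pyranone C5 shifts from the carbonyl carbon to the diazo carbon, and the carbonyl carbon becomes C6.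
3. 14 comes from trans ketone 12 by diazo transfer at the C3 methylene; 12 comes from enone 9 by conjugate reduction, the 2,5-trans (diequatorial) relation being the stable one.
4. 9 comes from 5-iodo enone 5 and benzylzinc reagent 8 (Negishi coupling); 5 comes from the catalytic asymmetric hetero-Diels–Alder adduct 4 of O-benzylvanillin 1 and siloxy diene 2, which sets C2.
5. Ring order: the pyranone ring is made first (step 1) and contracted to the oxolane in step 7; no other ring is built.

Key step: step 7

Numbering used: oxolane O1, C2 (aryl), C3, C4 (benzyl), C5, with C6 exocyclic on C3; pyranone O1, C2 (aryl), C3, C4 (C=O), C5 (benzyl), C6.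

Assumption: the Ti(OiPr)4–(R)-BINOL catalyst is taken to give the (R)-dihydropyranone, in line with the facial preference of this catalyst in related carbonyl additions; if the sense proves opposite, (S)-BINOL is used and nothing else changes.

**Route**

Step 1
Reactants: 1 O-benzylvanillin; 2 (E)-1-methoxy-3-(trimethylsilyloxy)buta-1,3-diene
Product: 4 (R)-2-[4-(benzyloxy)-3-methoxyphenyl]-2,3-dihydro-4H-pyran-4-one, via Mukaiyama aldol silyl ether 3 (not isolated)
Conditions: Ti(OiPr)4 (10 mol %), (R)-BINOL (20 mol %), 4 Å MS, Et2O, −20 °C; then CF3CO2H, CH2Cl2, 0 °C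
Reagents that add atoms: none
Why: Catalytic asymmetric hetero-Diels–Alder reaction run in its Mukaiyama-aldol/cyclisation form, in which the chiral titanium binaphtholate activates the aldehyde and exposes one carbonyl face to the diene terminus, setting C2 as R, after which acid closes the pyranone with loss of methanol and the silyl group.

Step 2
Reactants: 4 (R)-2-[4-(benzyloxy)-3-methoxyphenyl]-2,3-dihydro-4H-pyran-4-one
Product: 5 (R)-2-[4-(benzyloxy)-3-methoxyphenyl]-5-iodo-2,3-dihydro-4H-pyran-4-one
Conditions: I2, pyridine, CH2Cl2, 0 °C → rt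
Reagents that add atoms: iodine II
Why: Electrophilic α-iodination of a β-alkoxy enone (iodine–pyridine), in which C5 is the nucleophilic enol-ether carbon and pyridine removes the proton, while C2 and the arene are not expected to react under these mild conditions.

Step 3
Reactants: 6 [4-(benzyloxy)-3-methoxyphenyl]methanol
Product: 7 4-(benzyloxy)-3-methoxybenzyl chloride
Conditions: SOCl2, CH2Cl2, 0 °C → rt
Reagents that add atoms: thionyl chloride O=S(Cl)Cl
Why: Chlorodehydroxylation of an electron-rich benzylic alcohol through its chlorosulfite, with no stereocentre involved and the aryl benzyl ether inert.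

Step 4
Reactants: 5 (R)-2-[4-(benzyloxy)-3-methoxyphenyl]-5-iodo-2,3-dihydro-4H-pyran-4-one; 7 4-(benzyloxy)-3-methoxybenzyl chloride
Product: 9 (R)-2-[4-(benzyloxy)-3-methoxyphenyl]-5-[4-(benzyloxy)-3-methoxybenzyl]-2,3-dihydro-4H-pyran-4-one, via benzylzinc chloride 8 (not isolated)
Conditions: 7, Zn dust, LiCl, THF, 25 °C; then 5, Pd(PPh3)4 (5 mol %), THF, 25–40 °C
Reagents that add atoms: zinc [Zn] (zinc atom of 8 only)
Why: Negishi cross-coupling, in which LiCl-assisted zinc insertion into the benzylic C–Cl bond gives 8 and Pd(PPh3)4 (zerovalent palladium) joins it to the sp2 C5–I carbon of the α-iodo enone, a substrate class for which benzylzinc reagents are established partners, while the non-basic organozinc leaves C2 untouched.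

Step 5
Reactants: 9 (R)-2-[4-(benzyloxy)-3-methoxyphenyl]-5-[4-(benzyloxy)-3-methoxybenzyl]-2,3-dihydro-4H-pyran-4-one
Product: 12 (2R,5R)-2-[4-(benzyloxy)-3-methoxyphenyl]-5-[4-(benzyloxy)-3-methoxybenzyl]tetrahydro-4H-pyran-4-one (trans), via lithium enolate 10 (not isolated), via ketone C5-epimer mixture 11 (not isolated)
Conditions: LiBH(s-Bu)3, THF, −78 °C; AcOH, −78 °C; work-up; then DBU (0.2 equiv), CH2Cl2, 25 °C
Reagents that add atoms: none
Why: Conjugate (1,4) hydride reduction of the β-alkoxy enone gives enolate 10, axial protonation of which should already favour the equatorial benzyl group, and amine-base equilibration through the enol then converges C5 on the trans isomer (R) in which the C2 aryl and C5 benzyl groups are both equatorial, C2 being the controlling centre.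

Step 6
Reactants: 12 (2R,5R)-2-[4-(benzyloxy)-3-methoxyphenyl]-5-[4-(benzyloxy)-3-methoxybenzyl]tetrahydro-4H-pyran-4-one
Product: 14 (2S,5R)-2-[4-(benzyloxy)-3-methoxyphenyl]-5-[4-(benzyloxy)-3-methoxybenzyl]-3-diazotetrahydro-4H-pyran-4-one, via 3-trifluoroacetyl ketone 13 (not isolated)
Conditions: LiN(SiMe3)2, THF, −78 °C; CF3CO2CH2CF3, −78 °C; aq HCl work-up; then MsN3, Et3N, H2O (1 equiv), MeCN, 25 °C
Reagents that add atoms: methanesulfonyl azide CS(=O)(=O)N=[N+]=[N-]; 2,2,2-trifluoroethyl trifluoroacetate O=C(OCC(F)(F)F)C(F)(F)F (trifluoroacetyl group of 13 only)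
Why: Detrifluoroacetylative diazo transfer, in which the hindered amide base removes a proton kinetically from the C3 methylene and not from the C5 methine, C-trifluoroacylation activates that position alone, and the sulfonyl azide then delivers N2 with loss of the trifluoroacetyl group as its sulfonamide, so that C2 and C5 are not touched (the C2 descriptor changes to S only because the diazo carbon now outranks the aryl group).

Step 7
Reactants: 14 (2S,5R)-2-[4-(benzyloxy)-3-methoxyphenyl]-5-[4-(benzyloxy)-3-methoxybenzyl]-3-diazotetrahydro-4H-pyran-4-one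
Product: 17 methyl (2R,3R,4S)-2-[4-(benzyloxy)-3-methoxyphenyl]-4-[4-(benzyloxy)-3-methoxybenzyl]tetrahydrofuran-3-carboxylate, via ketene 15 (not isolated), via ester C3-epimer mixture 16 (not isolated)
Conditions: hν (365 nm, Pyrex), MeOH–THF, 0–10 °C; then NaOMe (0.3 equiv), MeOH, 25 °C
Reagents that add atoms: methanol CO
Why: Direct irradiation of the diazo ketone, whose C=N2 and C=O groups are held s-Z by the ring, expels N2 while the C4–C5 ring bond shifts to the diazo carbon (photochemical Wolff rearrangement of a cyclic α-diazo ketone, the established ring contraction of 2-diazocycloalkanones to cycloalkanecarboxylates), and ketene 15 is trapped by methanol. The oxolane is closed by this 1,2-shift from carbon to carbon, which makes the C3–C4 bond of the target ring out of a six-membered ring, so it is a ring contraction and no exo or endo cyclisation geometry has to be met. The migrating carbon moves with retention, so the 2,5-trans relation of 14 becomes the 2,4-trans relation of the oxolane, and C2 is not involved. The one new centre, C3, is first set by protonation of the ester enol and is then brought to equilibrium by NaOMe through the ester enolate, which is expected to put the ester anti to the aryl group bonded directly to C2 and therefore cis to the more flexible benzyl arm on C4 (2,3-trans-3,4-cis, as in the target). The step needs carbon migration to win over 1,2-hydride shift from the benzylic, oxygen-bearing C2–H and over O–H insertion, and the locked s-Z geometry together with metal-free photolysis favours the concerted shift. Opening of the ester enolate by loss of O1 from C2 would be the reverse of a 5-endo-trig closure and should not compete under catalytic base at 25 °C.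

Step 8
Reactants: 17 methyl (2R,3R,4S)-2-[4-(benzyloxy)-3-methoxyphenyl]-4-[4-(benzyloxy)-3-methoxybenzyl]tetrahydrofuran-3-carboxylate
Product: 18 [(2R,3S,4S)-2-[4-(benzyloxy)-3-methoxyphenyl]-4-[4-(benzyloxy)-3-methoxybenzyl]tetrahydrofuran-3-yl]methanol
Conditions: LiAlH4, THF, 0 °C
Reagents that add atoms: none
Why: Hydride reduction of the methyl ester to the primary alcohol, which is faster than α-deprotonation at 0 °C, so C3 keeps its configuration (its descriptor becomes S only because the exocyclic carbon drops in priority) and the benzyl ethers and the oxolane are inert.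

Step 9
Reactants: 18 [(2R,3S,4S)-2-[4-(benzyloxy)-3-methoxyphenyl]-4-[4-(benzyloxy)-3-methoxybenzyl]tetrahydrofuran-3-yl]methanol; 19 4-(benzyloxy)benzoic acid
Product: 21 [(2R,3S,4S)-2-[4-(benzyloxy)-3-methoxyphenyl]-4-[4-(benzyloxy)-3-methoxybenzyl]tetrahydrofuran-3-yl]methyl 4-(benzyloxy)benzoate, via 4-(benzyloxy)benzoyl chloride 20 (not isolated)
Conditions: 19, (COCl)2, DMF (cat.), CH2Cl2, 0 °C → rt, evaporate; then 18, Et3N, DMAP (cat.), CH2Cl2, 0 °C → rt
Reagents that add atoms: oxalyl chloride O=C(Cl)C(=O)Cl (chlorine of 20 only)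
Why: Acylation of the primary alcohol by the acid chloride made in the flask, under nucleophilic catalysis by DMAP, with no stereocentre touched.

Step 10
Reactants: 21 [(2R,3S,4S)-2-[4-(benzyloxy)-3-methoxyphenyl]-4-[4-(benzyloxy)-3-methoxybenzyl]tetrahydrofuran-3-yl]methyl 4-(benzyloxy)benzoate
Product: 22 agastinol
Conditions: H2 (1 atm), 10% Pd/C, EtOAc, 25 °C
Reagents that add atoms: none
Why: Catalytic hydrogenolysis of the three aryl benzyl ethers, which in a neutral aprotic solvent at 1 atm should cleave much faster than the cyclic benzylic C2–O1 bond, so that stopping at full debenzylation leaves the oxolane and its three stereocentres intact.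

**Compound list**

1 | 4-(benzyloxy)-3-methoxybenzaldehyde (O-benzylvanillin) | COc1cc(C=O)ccc1OCc1ccccc1 | starting material
2 | (E)-1-methoxy-3-(trimethylsilyloxy)buta-1,3-diene | CO/C=C/C(=C)O[Si](C)(C)C | starting material
3 | (R,E)-5-[4-(benzyloxy)-3-methoxyphenyl]-1-methoxy-5-(trimethylsilyloxy)pent-1-en-3-one (Mukaiyama aldol silyl ether, not isolated) | CO/C=C/C(=O)C[C@@H](O[Si](C)(C)C)c1ccc(OCc2ccccc2)c(OC)c1 | intermediate
4 | (R)-2-[4-(benzyloxy)-3-methoxyphenyl]-2,3-dihydro-4H-pyran-4-one | O=C1C=CO[C@@H](c2ccc(OCc3ccccc3)c(OC)c2)C1 | intermediate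
5 | (R)-2-[4-(benzyloxy)-3-methoxyphenyl]-5-iodo-2,3-dihydro-4H-pyran-4-one | O=C1C(I)=CO[C@@H](c2ccc(OCc3ccccc3)c(OC)c2)C1 | intermediate
6 | [4-(benzyloxy)-3-methoxyphenyl]methanol | COc1cc(CO)ccc1OCc1ccccc1 | starting material
7 | 4-(benzyloxy)-3-methoxybenzyl chloride | COc1cc(CCl)ccc1OCc1ccccc1 | intermediate
8 | [4-(benzyloxy)-3-methoxybenzyl]zinc chloride (not isolated) | COc1cc(C[Zn]Cl)ccc1OCc1ccccc1 | intermediate
9 | (R)-2-[4-(benzyloxy)-3-methoxyphenyl]-5-[4-(benzyloxy)-3-methoxybenzyl]-2,3-dihydro-4H-pyran-4-one | O=C1C(Cc2ccc(OCc3ccccc3)c(OC)c2)=CO[C@@H](c2ccc(OCc3ccccc3)c(OC)c2)C1 | intermediate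
10 | lithium (R)-6-[4-(benzyloxy)-3-methoxyphenyl]-3-[4-(benzyloxy)-3-methoxybenzyl]-5,6-dihydro-2H-pyran-4-olate (enolate, not isolated) | [Li+].[O-]C1=C(Cc2ccc(OCc3ccccc3)c(OC)c2)CO[C@@H](c2ccc(OCc3ccccc3)c(OC)c2)C1 | intermediate
11 | (2R)-2-[4-(benzyloxy)-3-methoxyphenyl]-5-[4-(benzyloxy)-3-methoxybenzyl]tetrahydro-4H-pyran-4-one, mixture of C5 epimers (not isolated) | COc1cc(CC2CO[C@@H](c3ccc(OCc4ccccc4)c(OC)c3)CC2=O)ccc1OCc1ccccc1 | intermediate
12 | (2R,5R)-2-[4-(benzyloxy)-3-methoxyphenyl]-5-[4-(benzyloxy)-3-methoxybenzyl]tetrahydro-4H-pyran-4-one (trans) | COc1cc(C[C@@H]2CO[C@@H](c3ccc(OCc4ccccc4)c(OC)c3)CC2=O)ccc1OCc1ccccc1 | intermediate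
13 | (2R,5R)-2-[4-(benzyloxy)-3-methoxyphenyl]-5-[4-(benzyloxy)-3-methoxybenzyl]-3-(trifluoroacetyl)tetrahydro-4H-pyran-4-one, C3 undefined and largely enolised (not isolated) | COc1cc(C[C@@H]2CO[C@@H](c3ccc(OCc4ccccc4)c(OC)c3)C(C(=O)C(F)(F)F)C2=O)ccc1OCc1ccccc1 | intermediate
14 | (2S,5R)-2-[4-(benzyloxy)-3-methoxyphenyl]-5-[4-(benzyloxy)-3-methoxybenzyl]-3-diazotetrahydro-4H-pyran-4-one (trans; key-step precursor) | COc1cc(C[C@@H]2CO[C@@H](c3ccc(OCc4ccccc4)c(OC)c3)C(=[N+]=[N-])C2=O)ccc1OCc1ccccc1 | intermediate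
15 | (2S,4S)-2-[4-(benzyloxy)-3-methoxyphenyl]-4-[4-(benzyloxy)-3-methoxybenzyl]-3-(oxomethylidene)tetrahydrofuran (ketene, not isolated) | COc1cc(C[C@@H]2CO[C@@H](c3ccc(OCc4ccccc4)c(OC)c3)C2=C=O)ccc1OCc1ccccc1 | intermediate
16 | methyl (2R,4S)-2-[4-(benzyloxy)-3-methoxyphenyl]-4-[4-(benzyloxy)-3-methoxybenzyl]tetrahydrofuran-3-carboxylate, mixture of C3 epimers (not isolated) | COc1cc(C[C@@H]2CO[C@@H](c3ccc(OCc4ccccc4)c(OC)c3)C2C(=O)OC)ccc1OCc1ccccc1 | intermediate
17 | methyl (2R,3R,4S)-2-[4-(benzyloxy)-3-methoxyphenyl]-4-[4-(benzyloxy)-3-methoxybenzyl]tetrahydrofuran-3-carboxylate (key-step product) | COc1cc(C[C@@H]2CO[C@@H](c3ccc(OCc4ccccc4)c(OC)c3)[C@@H]2C(=O)OC)ccc1OCc1ccccc1 | intermediate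
18 | [(2R,3S,4S)-2-[4-(benzyloxy)-3-methoxyphenyl]-4-[4-(benzyloxy)-3-methoxybenzyl]tetrahydrofuran-3-yl]methanol | COc1cc(C[C@@H]2CO[C@@H](c3ccc(OCc4ccccc4)c(OC)c3)[C@@H]2CO)ccc1OCc1ccccc1 | intermediate
19 | 4-(benzyloxy)benzoic acid | O=C(O)c1ccc(OCc2ccccc2)cc1 | starting material
20 | 4-(benzyloxy)benzoyl chloride (not isolated) | O=C(Cl)c1ccc(OCc2ccccc2)cc1 | intermediate
21 | [(2R,3S,4S)-2-[4-(benzyloxy)-3-methoxyphenyl]-4-[4-(benzyloxy)-3-methoxybenzyl]tetrahydrofuran-3-yl]methyl 4-(benzyloxy)benzoate | COc1cc(C[C@@H]2CO[C@@H](c3ccc(OCc4ccccc4)c(OC)c3)[C@@H]2COC(=O)c2ccc(OCc3ccccc3)cc2)ccc1OCc1ccccc1 | intermediate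
22 | agastinol, [(2R,3S,4S)-2-(4-hydroxy-3-methoxyphenyl)-4-(4-hydroxy-3-methoxybenzyl)tetrahydrofuran-3-yl]methyl 4-hydroxybenzoate | COc1cc(C[C@@H]2CO[C@@H](c3ccc(O)c(OC)c3)[C@@H]2COC(=O)c2ccc(O)cc2)ccc1O | target

**Step count and risks**

Total step count: 10. Longest linear sequence: 9 steps (steps 1, 2, 4, 5, 6, 7, 8, 9, 10, from O-benzylvanillin 1); step 3 is a one-step side branch.

Steps most likely to fail:

Step 7. The excited diazo ketone may lose N2 to a free carbene, which then undergoes 1,2-hydride shift from the benzylic, oxygen-bearing C2–H to give an enone, or inserts into the O–H bond of methanol, instead of contracting the ring. The C3 equilibrium may also be only modestly biased; in that case the minor C3 epimer is separated and returned to the NaOMe treatment. The fallback is a carbene-free ring contraction that sets out from ketone 12. Kinetic silylation (LiN(SiMe3)2, Me3SiCl, THF, −78 °C) should give the trimethylsilyl enol ether F1. Nonafluorobutanesulfonyl azide in MeCN at 0–25 °C adds across the enol ether, and the resulting triazoline loses N2 with the same shift of the benzyl-bearing carbon; aqueous work-up should then give the ring-contracted N-sulfonyl carboxamide F2. N-Methylation with Me3SiCHN2 in MeOH–toluene gives the activated N-methyl-N-sulfonyl amide F3. NaOMe in MeOH should cleave F3 to the methyl ester and equilibrate C3 in the same operation, so that the fallback comes back to the route at ester 17.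

Step 6. Deprotonation may not discriminate cleanly between C3 and C5, and the C3 enolate may open the ring by loss of O1 from C2, which would also erase C2. The fallback avoids strong base and sets out from ketone 12. Heating with Me2NCH(OMe)2 in toluene at 90 °C, a condensation possible only at a methylene, should give the enaminone F4. Diazo transfer to this enaminone with MsN3 in MeCN at 25 °C proceeds by cycloaddition and fragmentation with loss of the formamidine, and comes back to the route at diazo ketone 14.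

Step 5. Competing 1,2-reduction, incomplete facial control in the protonation and slow erosion of C2 by reversible ring opening during the base equilibration may leave trans ketone 12 impure. The fallback sets C5 by substrate-directed hydrogenation instead of equilibration and sets out from enone 9. Luche reduction (NaBH4, CeCl3·7H2O, MeOH, −78 °C) should give the 2,4-cis allylic alcohol F5. Hydrogenation with [Ir(cod)(PCy3)(py)]PF6 and H2 in CH2Cl2 delivers hydrogen to the enol-ether double bond from the face of the hydroxyl group, giving the all-equatorial alcohol F6 with the benzyl group trans to the aryl group. Oxidation with Dess–Martin periodinane comes back to the route at ketone 12.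

**Further compounds**

F1 | step 7 | (2R,5R)-2-[4-(benzyloxy)-3-methoxyphenyl]-5-[4-(benzyloxy)-3-methoxybenzyl]-4-(trimethylsilyloxy)-5,6-dihydro-2H-pyran | COc1cc(C[C@@H]2CO[C@@H](c3ccc(OCc4ccccc4)c(OC)c3)C=C2O[Si](C)(C)C)ccc1OCc1ccccc1
F2 | step 7 | (2R,4S)-2-[4-(benzyloxy)-3-methoxyphenyl]-4-[4-(benzyloxy)-3-methoxybenzyl]-N-(nonafluorobutylsulfonyl)tetrahydrofuran-3-carboxamide, mixture of C3 epimers | COc1cc(C[C@@H]2CO[C@@H](c3ccc(OCc4ccccc4)c(OC)c3)C2C(=O)NS(=O)(=O)C(F)(F)C(F)(F)C(F)(F)C(F)(F)F)ccc1OCc1ccccc1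
F3 | step 7 | (2R,4S)-2-[4-(benzyloxy)-3-methoxyphenyl]-4-[4-(benzyloxy)-3-methoxybenzyl]-N-methyl-N-(nonafluorobutylsulfonyl)tetrahydrofuran-3-carboxamide, mixture of C3 epimers | COc1cc(C[C@@H]2CO[C@@H](c3ccc(OCc4ccccc4)c(OC)c3)C2C(=O)N(C)S(=O)(=O)C(F)(F)C(F)(F)C(F)(F)C(F)(F)F)ccc1OCc1ccccc1
F4 | step 6 | (2S,5R)-2-[4-(benzyloxy)-3-methoxyphenyl]-5-[4-(benzyloxy)-3-methoxybenzyl]-3-[(dimethylamino)methylidene]tetrahydro-4H-pyran-4-one | COc1cc(C[C@@H]2CO[C@@H](c3ccc(OCc4ccccc4)c(OC)c3)C(=CN(C)C)C2=O)ccc1OCc1ccccc1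
F5 | step 5 | (2R,4R)-2-[4-(benzyloxy)-3-methoxyphenyl]-5-[4-(benzyloxy)-3-methoxybenzyl]-3,4-dihydro-2H-pyran-4-ol | COc1cc(CC2=CO[C@@H](c3ccc(OCc4ccccc4)c(OC)c3)C[C@H]2O)ccc1OCc1ccccc1
F6 | step 5 | (2R,4R,5R)-2-[4-(benzyloxy)-3-methoxyphenyl]-5-[4-(benzyloxy)-3-methoxybenzyl]tetrahydro-2H-pyran-4-ol | COc1cc(C[C@@H]2CO[C@@H](c3ccc(OCc4ccccc4)c(OC)c3)C[C@H]2O)ccc1OCc1ccccc1
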